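## Retrosynthetic overview

1. Target ⇒ MOM-protected aryl aldehyde (late directed ortho-lithiation/formylation, then acetal cleavage); the C8 methyl ⇒ C8 ketone (Wittig, face-selective hydrogenation).
2. C9 quaternary centre and C1=C10 alkene ⇒ deconjugative C-methylation of a bicyclic enone that already carries the arylmethyl group.
3. Ring A (the only ring built; C4–C5 bond, C5 relayed from C3) ⇒ a new dienamine-mediated, vinylogous epoxide-opening annulation of a monocyclic (S)-epoxy enone.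
4. C3, the first stereocentre ⇒ organocatalytic Shi epoxidation of an achiral homoprenyl enone.
5. Ring B and the arene are bought: cyclohexane-1,3-dione + aryl aldehyde (organocatalytic reductive alkylation), then Stork–Danheiser addition of the homoprenyl chain.

Assumption: decalin atoms carry drimane-type labels (ring A = C1, C2, C3, C4, C5, C10; ring B = C5–C10; C3 carbinol, C4 CMe2, C9 quaternary); Ar = 2,6-bis(methoxymethoxy)-4-[(methoxymethoxy)methyl]phenyl; the L-fructose-derived enantiomer of the Shi ketone is taken as available.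

## Route

Step 1
Reactants: 1 3,5-dihydroxybenzyl alcohol
Product: 2 1,3-bis(methoxymethoxy)-5-[(methoxymethoxy)methyl]benzene
Conditions: NaH (3.5 equiv), MOMCl (3.5 equiv), DMF, 0 °C → rt
Reagents that add atoms: chloromethyl methyl ether, COCCl
Why: Williamson-type acetal protection of both phenoxides and the benzylic alkoxide; the MOM groups later direct both ortho-lithiations and survive every basic step.

Step 2
Reactants: 2 1,3-bis(methoxymethoxy)-5-[(methoxymethoxy)methyl]benzene
Product: 4 2,6-bis(methoxymethoxy)-4-[(methoxymethoxy)methyl]benzaldehyde (ArCHO), via aryllithium 3 (not isolated)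
Conditions: n-BuLi (1.2 equiv), TMEDA, THF, 0 °C; DMF, 0 °C → rt; H2O
Reagents that add atoms: N,N-dimethylformamide, CN(C)C=O
Why: Directed ortho-metalation at the most acidic ring C–H (between the two OMOM groups) followed by Bouveault formylation of the aryllithium.

Step 3
Reactants: 4 ArCHO, 5 cyclohexane-1,3-dione
Product: 7 2-(ArCH2)cyclohexane-1,3-dione, via alkylidene dione 6 (not isolated)
Conditions: Hantzsch ester (1.1 equiv), DL-proline (20 mol %), CH2Cl2, rt
Reagents that add atoms: none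
Why: Organocatalytic three-component reductive alkylation (Knoevenagel condensation, then Hantzsch-ester transfer hydrogenation of the alkylidene dione) gives clean C-monoalkylation of the 1,3-dione; no stereocentre is formed.

Step 4
Reactants: 7 2-(ArCH2)cyclohexane-1,3-dione
Product: 8 3-methoxy-2-(ArCH2)cyclohex-2-en-1-one
Conditions: TMSCHN2 (1.5 equiv), PhMe–MeOH (4:1), 0 °C → rt
Reagents that add atoms: (trimethylsilyl)diazomethane, C[Si](C)(C)C=[N+]=[N-]
Why: Neutral O-methylation of the acidic vinylogous acid (diazoalkane esterification type) gives the vinylogous ester; the dione is symmetric, so only one regioisomer can form.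

Step 5
Reactants: 8 3-methoxy-2-(ArCH2)cyclohex-2-en-1-one, 9 5-bromo-2-methylpent-2-ene
Product: 12 2-(ArCH2)-3-(4-methylpent-3-en-1-yl)cyclohex-2-en-1-one, via Grignard reagent 10 (not isolated), via magnesium carbinolate 11 (not isolated)
Conditions: Mg, THF, rt (9 → 10); add 8, 0 °C → rt; then 1 M HCl, THF, 0 °C, 20 min
Reagents that add atoms: water, O
Why: Stork–Danheiser sequence: 1,2-addition of the Grignard reagent to the vinylogous ester carbonyl, then acid-induced ionisation/hydrolysis, transposes the enone and puts the chain on the β-carbon, while brief cold dilute acid spares the MOM ethers.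

Step 6
Reactants: 12 2-(ArCH2)-3-(4-methylpent-3-en-1-yl)cyclohex-2-en-1-one
Product: 13 2-(ArCH2)-3-{2-[(2S)-3,3-dimethyloxiran-2-yl]ethyl}cyclohex-2-en-1-one
Conditions: L-fructose-derived Shi ketone (ent-Shi ketone, 30 mol %), KHSO5 (Oxone, 1.6 equiv), K2CO3, Bu4NHSO4 (5 mol %), MeCN–CH2(OMe)2–aq. Na2B4O7 buffer, 0 °C
Reagents that add atoms: potassium peroxymonosulfate, [K+].[O-]S(=O)(=O)OO
Why: Shi asymmetric epoxidation: the chiral dioxirane attacks only the electron-rich trisubstituted alkene (the enone alkene is electron-poor) through the spiro transition state and sets C3 as (S), the first stereocentre (about 90% ee expected).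

Step 7
Reactants: 13 2-(ArCH2)-3-{2-[(2S)-3,3-dimethyloxiran-2-yl]ethyl}cyclohex-2-en-1-one
Product: 16 (4aR,6S)-1-(ArCH2)-6-hydroxy-5,5-dimethyl-4,4a,5,6,7,8-hexahydronaphthalen-2(3H)-one, via endocyclic dienamine 14 (not isolated), via cyclised dienamine 15 (not isolated)
Conditions: pyrrolidine (5 equiv), 4 Å MS, PhMe, 80 °C; evaporate; (CF3)2CHOH (10 equiv), CH2Cl2, −40 → 0 °C; then AcOH–NaOAc, THF–H2O, rt
Reagents that add atoms: water, O
Why: Proposed new method: an intramolecular vinylogous (γ-selective) C-alkylation of a pyrrolidine dienamine by a trisubstituted epoxide activated through hydrogen bonding to hexafluoroisopropanol, in which dienamine 14 (the only isomer of the equilibrating dienamine mixture that can close a six-membered ring) attacks the tertiary epoxide carbon C4 through C5 in a chair transition state with the C3–O bond equatorial, so that H5 becomes axial and cis to H3 (3S relays to 5R, which is also the thermodynamically preferred C5 epimer), while α-attack through C9 is blocked because it would join two quaternary carbons; the closest known reactions are the Stork dienamine alkylation, SN1-type γ-alkylations in dienamine catalysis and hexafluoroisopropanol-promoted epoxide-initiated cation–olefin cyclisations.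

Step 8
Reactants: 16 (4aR,6S)-1-(ArCH2)-6-hydroxy-5,5-dimethyl-4,4a,5,6,7,8-hexahydronaphthalen-2(3H)-one
Product: 18 (1R,4aR,6S)-1-(ArCH2)-6-hydroxy-1,5,5-trimethyl-3,4,4a,5,6,7-hexahydronaphthalen-2(1H)-one, via potassium dienolate 17 (not isolated)
Conditions: KOtBu (1.3 equiv), t-BuOH–THF, rt; MeI (3 equiv), 0 °C
Reagents that add atoms: iodomethane, CI
Why: Deconjugative α-alkylation of the thermodynamic heteroannular dienolate (γ-deprotonation at C1, not at the shielded C5–H): MeI attacks C9 along the axial trajectory of a chair-like transition state, on the face of the axial H5, so the new methyl is cis to H5, the arylmethyl group becomes equatorial and the alkene moves to C1=C10; the hindered C3 alkoxide is not methylated.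

Step 9
Reactants: 18 (1R,4aR,6S)-1-(ArCH2)-6-hydroxy-1,5,5-trimethyl-3,4,4a,5,6,7-hexahydronaphthalen-2(1H)-one
Product: 19 (2S,5S,8aR)-5-(ArCH2)-1,1,5-trimethyl-6-methylidene-1,2,3,5,6,7,8,8a-octahydronaphthalen-2-ol
Conditions: Ph3PCH3Br (4 equiv), KOtBu (3.8 equiv), PhMe, 90 °C
Reagents that add atoms: methyltriphenylphosphonium bromide, C[P+](c1ccccc1)(c1ccccc1)c1ccccc1.[Br-]
Why: Wittig methylenation with excess salt-free ylide at elevated temperature works on ketones flanked by a quaternary carbon; C9 cannot epimerise and the free alcohol only consumes one equivalent of ylide.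

Step 10
Reactants: 19 (2S,5S,8aR)-5-(ArCH2)-1,1,5-trimethyl-6-methylidene-1,2,3,5,6,7,8,8a-octahydronaphthalen-2-ol
Product: 20 (2S,5S,6R,8aR)-5-(ArCH2)-1,1,5,6-tetramethyl-1,2,3,5,6,7,8,8a-octahydronaphthalen-2-ol
Conditions: H2 (4 atm), RhCl(PPh3)3 (10 mol %), PhH–EtOH (1:1), 40 °C
Reagents that add atoms: none
Why: Homogeneous hydrogenation with RhCl(PPh3)3 reduces only the 1,1-disubstituted alkene (the trisubstituted C1=C10 alkene and the benzylic acetal are inert) and delivers hydrogen to C8 from the face opposite the axial C9 methyl, making the new C8 methyl equatorial and cis to the C9 methyl (8R).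

Step 11
Reactants: 20 (2S,5S,6R,8aR)-5-(ArCH2)-1,1,5,6-tetramethyl-1,2,3,5,6,7,8,8a-octahydronaphthalen-2-ol
Product: 22 2,4-bis(methoxymethoxy)-6-[(methoxymethoxy)methyl]-3-{[(1S,2R,4aR,6S)-6-hydroxy-1,2,5,5-tetramethyl-1,2,3,4,4a,5,6,7-octahydronaphthalen-1-yl]methyl}benzaldehyde, via dilithio species 21 (not isolated)
Conditions: s-BuLi (2.5 equiv), TMEDA, THF, −78 °C; DMF, −78 → 0 °C; H2O
Reagents that add atoms: N,N-dimethylformamide, CN(C)C=O
Why: Directed ortho-metalation (after deprotonation of the C3 alcohol) at one of the two constitutionally equivalent aryl C–H positions, each flanked by OMOM and CH2OMOM, then Bouveault formylation places the aldehyde exactly where the target has it.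

Step 12
Reactants: 22 MOM-protected aldehyde
Product: 23 2,4-dihydroxy-6-(hydroxymethyl)-3-{[(1S,2R,4aR,6S)-6-hydroxy-1,2,5,5-tetramethyl-1,2,3,4,4a,5,6,7-octahydronaphthalen-1-yl]methyl}benzaldehyde (target; 3S,5R,8R,9S in decalin labels)
Conditions: Me2BBr (8 equiv), 2,6-di-tert-butylpyridine (2 equiv), CH2Cl2, −78 °C; then THF–sat. aq. NaHCO3, 0 °C
Reagents that add atoms: none
Why: Lewis-acid cleavage of all three MOM acetals (boron coordination, bromide attack at the acetal carbon) at −78 °C under proton-free conditions, which avoids acid-induced addition of the freed phenol to the C1=C10 alkene and acetalisation of the hydroxy aldehyde.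

## Compound list

1 | 3,5-dihydroxybenzyl alcohol | OCc1cc(O)cc(O)c1 | starting material
2 | 1,3-bis(methoxymethoxy)-5-[(methoxymethoxy)methyl]benzene | COCOCc1cc(OCOC)cc(OCOC)c1 | intermediate
3 | {2,6-bis(methoxymethoxy)-4-[(methoxymethoxy)methyl]phenyl}lithium | [Li]c1c(OCOC)cc(COCOC)cc1OCOC | intermediate (not isolated)
4 | 2,6-bis(methoxymethoxy)-4-[(methoxymethoxy)methyl]benzaldehyde | O=Cc1c(OCOC)cc(COCOC)cc1OCOC | intermediate
5 | cyclohexane-1,3-dione | O=C1CCCC(=O)C1 | starting material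
6 | 2-(arylmethylidene)cyclohexane-1,3-dione | O=C1CCCC(=O)C1=Cc1c(OCOC)cc(COCOC)cc1OCOC | intermediate (not isolated)
7 | 2-(ArCH2)cyclohexane-1,3-dione | O=C1CCCC(=O)C1Cc1c(OCOC)cc(COCOC)cc1OCOC | intermediate
8 | 3-methoxy-2-(ArCH2)cyclohex-2-en-1-one | COC1=C(Cc2c(OCOC)cc(COCOC)cc2OCOC)C(=O)CCC1 | intermediate
9 | 5-bromo-2-methylpent-2-ene | CC(C)=CCCBr | starting material
10 | (4-methylpent-3-en-1-yl)magnesium bromide | CC(C)=CCC[Mg]Br | intermediate (not isolated)
11 | bromomagnesium 3-methoxy-1-(4-methylpent-3-en-1-yl)-2-(ArCH2)cyclohex-2-en-1-olate (racemic) | COC1=C(Cc2c(OCOC)cc(COCOC)cc2OCOC)C(CCC=C(C)C)(O[Mg]Br)CCC1 | intermediate (not isolated)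
12 | 2-(ArCH2)-3-(4-methylpent-3-en-1-yl)cyclohex-2-en-1-one | O=C1CCCC(CCC=C(C)C)=C1Cc1c(OCOC)cc(COCOC)cc1OCOC | intermediate
13 | 2-(ArCH2)-3-{2-[(2S)-3,3-dimethyloxiran-2-yl]ethyl}cyclohex-2-en-1-one | O=C1CCCC(CC[C@@H]2OC2(C)C)=C1Cc1c(OCOC)cc(COCOC)cc1OCOC | intermediate
14 | 1-[2-(ArCH2)-3-{2-[(2S)-3,3-dimethyloxiran-2-yl]ethyl}cyclohexa-1,3-dien-1-yl]pyrrolidine | N1(CCCC1)C1=C(Cc2c(OCOC)cc(COCOC)cc2OCOC)C(CC[C@@H]2OC2(C)C)=CCC1 | intermediate (not isolated)
15 | (2S,8aR)-5-(ArCH2)-1,1-dimethyl-6-(pyrrolidin-1-yl)-1,2,3,7,8,8a-hexahydronaphthalen-2-ol (neutral dienamine tautomer of the cyclised iminium) | N1(CCCC1)C1=C(Cc2c(OCOC)cc(COCOC)cc2OCOC)C2=CC[C@H](O)C(C)(C)[C@@H]2CC1 | intermediate (not isolated)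
16 | (4aR,6S)-1-(ArCH2)-6-hydroxy-5,5-dimethyl-4,4a,5,6,7,8-hexahydronaphthalen-2(3H)-one (3S,5R) | O=C1CC[C@@H]2C(CC[C@H](O)C2(C)C)=C1Cc1c(OCOC)cc(COCOC)cc1OCOC | intermediate
17 | potassium heteroannular dienolate of 16 (O–C8=C9–C10=C1) | [K+].[O-]C1=C(Cc2c(OCOC)cc(COCOC)cc2OCOC)C2=CC[C@H](O)C(C)(C)[C@@H]2CC1 | intermediate (not isolated)
18 | (1R,4aR,6S)-1-(ArCH2)-6-hydroxy-1,5,5-trimethyl-3,4,4a,5,6,7-hexahydronaphthalen-2(1H)-one (3S,5R,9R) | O=C1CC[C@@H]2C(=CC[C@H](O)C2(C)C)[C@@]1(C)Cc1c(OCOC)cc(COCOC)cc1OCOC | intermediate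
19 | (2S,5S,8aR)-5-(ArCH2)-1,1,5-trimethyl-6-methylidene-1,2,3,5,6,7,8,8a-octahydronaphthalen-2-ol (3S,5R,9S) | C=C1CC[C@@H]2C(=CC[C@H](O)C2(C)C)[C@@]1(C)Cc1c(OCOC)cc(COCOC)cc1OCOC | intermediate
20 | (2S,5S,6R,8aR)-5-(ArCH2)-1,1,5,6-tetramethyl-1,2,3,5,6,7,8,8a-octahydronaphthalen-2-ol (3S,5R,8R,9S) | C[C@@H]1CC[C@@H]2C(=CC[C@H](O)C2(C)C)[C@@]1(C)Cc1c(OCOC)cc(COCOC)cc1OCOC | intermediate
21 | lithium alkoxide/aryllithium of 20 (Li on C3–O and on the ring carbon between OMOM and CH2OMOM) | C[C@@H]1CC[C@@H]2C(=CC[C@H](O[Li])C2(C)C)[C@@]1(C)Cc1c(OCOC)cc(COCOC)c([Li])c1OCOC | intermediate (not isolated)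
22 | 2,4-bis(methoxymethoxy)-6-[(methoxymethoxy)methyl]-3-{[(1S,2R,4aR,6S)-6-hydroxy-1,2,5,5-tetramethyl-1,2,3,4,4a,5,6,7-octahydronaphthalen-1-yl]methyl}benzaldehyde | C[C@@H]1CC[C@@H]2C(=CC[C@H](O)C2(C)C)[C@@]1(C)Cc1c(OCOC)cc(COCOC)c(C=O)c1OCOC | intermediate
23 | 2,4-dihydroxy-6-(hydroxymethyl)-3-{[(1S,2R,4aR,6S)-6-hydroxy-1,2,5,5-tetramethyl-1,2,3,4,4a,5,6,7-octahydronaphthalen-1-yl]methyl}benzaldehyde | C[C@@H]1CC[C@@H]2C(=CC[C@H](O)C2(C)C)[C@@]1(C)Cc1c(O)cc(CO)c(C=O)c1O | target

## Step count and risks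

Total steps: 12. Longest linear sequence: 12 (1 → 23; 5 and 9 enter as purchased materials).

**Step 7 (the proposed new annulation).** Risks are Meinwald rearrangement of the activated epoxide, attack at the secondary epoxide carbon, or sluggish dienamine formation. The fallback uses known chemistry, sets out from 13 and returns at 16. Epoxy enone 13 is deconjugated the classical way (KOtBu, t-BuOH–THF, 0 °C, then inverse quench into cold aqueous AcOH; kinetic α-protonation of the dienolate). This gives the β,γ-unsaturated ketone 2-(ArCH2)-3-{2-[(2S)-3,3-dimethyloxiran-2-yl]ethyl}cyclohex-3-en-1-one F1 (C9 epimers, which do not matter). Its isolated trisubstituted C5=C10 alkene then terminates an ordinary Lewis-acid epoxide–alkene cyclisation (MeAlCl2, CH2Cl2, −78 °C). The same chair forms the C4–C5 bond, and the C10 cation loses the acidic H9 to give 16; DBU moves any unconjugated isomer into conjugation.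

**Step 8 (facial selectivity at C9, over-methylation).** If MeI enters mainly trans to H5, the two C9 substituents are introduced in the opposite order, so that the arylmethyl group takes the preferred trajectory. This fallback sets out from 9 and 4 and returns at 18.
- Grignard reagent 10 is added to commercial 3-ethoxy-2-methylcyclohex-2-en-1-one, and acid work-up gives 2-methyl-3-(4-methylpent-3-en-1-yl)cyclohex-2-en-1-one F2.
- Shi epoxidation as in step 6 gives 3-{2-[(2S)-3,3-dimethyloxiran-2-yl]ethyl}-2-methylcyclohex-2-en-1-one F3.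
- Annulation as in step 7 gives (4aR,6S)-6-hydroxy-1,5,5-trimethyl-4,4a,5,6,7,8-hexahydronaphthalen-2(3H)-one F4.
- Aldehyde 4 is reduced (NaBH4, MeOH) to {2,6-bis(methoxymethoxy)-4-[(methoxymethoxy)methyl]phenyl}methanol F5 and converted (CBr4, PPh3, CH2Cl2, 0 °C) into 2-(bromomethyl)-1,3-bis(methoxymethoxy)-5-[(methoxymethoxy)methyl]benzene F6.
- The dienolate of F4 (KOtBu, t-BuOH–THF) is alkylated with F6 to give 18.

**Step 10 (face selectivity at C8, slow reduction of a hindered alkene).** The fallback sets out from 19 and returns at 20. Hydroboration with the bulky 9-BBN (THF, 60 °C; NaOH, H2O2) is inert to the C1=C10 alkene and much more sensitive to the axial C9 methyl. It gives (2S,5S,6R,8aR)-5-(ArCH2)-6-(hydroxymethyl)-1,1,5-trimethyl-1,2,3,5,6,7,8,8a-octahydronaphthalen-2-ol F7. Selective sulfonylation of the primary alcohol (TsCl, pyridine, 0 °C) gives [(1S,2R,4aR,6S)-1-(ArCH2)-6-hydroxy-1,5,5-trimethyl-1,2,3,4,4a,5,6,7-octahydronaphthalen-2-yl]methyl 4-methylbenzenesulfonate F8. Reduction with LiEt3BH (THF, 0 °C → rt) gives 20.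

## Further compounds

F1 | step 7 | 2-(ArCH2)-3-{2-[(2S)-3,3-dimethyloxiran-2-yl]ethyl}cyclohex-3-en-1-one (C2 epimers) | O=C1CCC=C(CC[C@@H]2OC2(C)C)C1Cc1c(OCOC)cc(COCOC)cc1OCOC
F2 | step 8 | 2-methyl-3-(4-methylpent-3-en-1-yl)cyclohex-2-en-1-one | O=C1CCCC(CCC=C(C)C)=C1C
F3 | step 8 | 3-{2-[(2S)-3,3-dimethyloxiran-2-yl]ethyl}-2-methylcyclohex-2-en-1-one | O=C1CCCC(CC[C@@H]2OC2(C)C)=C1C
F4 | step 8 | (4aR,6S)-6-hydroxy-1,5,5-trimethyl-4,4a,5,6,7,8-hexahydronaphthalen-2(3H)-one | O=C1CC[C@@H]2C(CC[C@H](O)C2(C)C)=C1C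
F5 | step 8 | {2,6-bis(methoxymethoxy)-4-[(methoxymethoxy)methyl]phenyl}methanol | OCc1c(OCOC)cc(COCOC)cc1OCOC
F6 | step 8 | 2-(bromomethyl)-1,3-bis(methoxymethoxy)-5-[(methoxymethoxy)methyl]benzene | BrCc1c(OCOC)cc(COCOC)cc1OCOC
F7 | step 10 | (2S,5S,6R,8aR)-5-(ArCH2)-6-(hydroxymethyl)-1,1,5-trimethyl-1,2,3,5,6,7,8,8a-octahydronaphthalen-2-ol | OC[C@@H]1CC[C@@H]2C(=CC[C@H](O)C2(C)C)[C@@]1(C)Cc1c(OCOC)cc(COCOC)cc1OCOC
F8 | step 10 | [(1S,2R,4aR,6S)-1-(ArCH2)-6-hydroxy-1,5,5-trimethyl-1,2,3,4,4a,5,6,7-octahydronaphthalen-2-yl]methyl 4-methylbenzenesulfonate | Cc1ccc(cc1)S(=O)(=O)OC[C@@H]1CC[C@@H]2C(=CC[C@H](O)C2(C)C)[C@@]1(C)Cc1c(OCOC)cc(COCOC)cc1OCOC
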